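(Readings and results were generated by integration with constants of no real substance; noise was put on by code.)

Read the plateaus first.

| setting | midnight | spring | flask |
|---|---|---|---|
| starting material | 0.090 M | 0.14 M | 0.18 M |
| remark | run made earlier | run made earlier |  |
| time |  |  | 12 h |

| run | time / h | target / % | side product A / % | starting material / % |
|---|---|---|---|---|
| midnight | 2.50 | 33 | 23 | 0 |
| midnight | 5.00 | 43 | 26 | 0 |
| midnight | 8.00 | 45 | 23 | 0 |
| midnight | 10.0 | 45 | 29 | 0 |
| midnight | 12.0 | 45 | 22 | 1 |
| spring | 1.00 | 10 | 14 | 17 |
| spring | 3.00 | 35 | 25 | 1 |
| spring | 6.00 | 46 | 26 | 0 |
| spring | 8.00 | 46 | 25 | 0 |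
| spring | 12.0 | 46 | 25 | 1 |

(standard deviation of a reading: 1.5 percentage points)

1. ratio of target to side product A at 20 min
2. ratio of target to side product A at 2.0 h
3. ratio of target to side product A at 12 h
4. which of target and side product A there is more of at 12 h



A bench rule of thumb: a share of the charge that holds still when the charge changes may be carried to a new charge. The spring run holds 1.56 times the charge of the midnight run, yet target ends at 46% there against 45% at midnight, so the rule is tried on the flask, whose charge is 1.29 times the spring charge. The last spring readings, 46% of target and 25% of side product A with starting material at 1%, give 1.84. This is the end split, the ratio of target to side product A once the readings of both have stopped rising, an overall selectivity between the two. This reckoning puts the flask at 1.84 after 12 h, with target ahead.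

But the end split describes end states. The spring readings give 0.714 at 1.00 h and 1.40 at 3.00 h, so the ratio at 2.0 h is placed between these two readings. The early time 20 min is 0.333 of the earliest spring time, which puts it beyond the readings, and there the end split says nothing.

The forecast gives 0.5, 1.2 and 1.83, with target ahead at 12 h, on the ground that the “plateaus and time scales barely change”.

The simulation of the flask gives 0.150, 1.12 and 1.91, with target ahead, 46.4% against 24.3% of side product A. The end split of 1.84 stands beside 1.91, and 1.12 lies between 0.714 and 1.40. The forecast at 20 min is 3.33 times the flask's value, on the far side of the border.

    starting material → intermediate A (k = 0.0304 min⁻¹)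
    intermediate B → intermediate C (k = 0.143 min⁻¹)
    intermediate C → target (k = 0.00833 min⁻¹)
    intermediate A → side product A (k = 0.0129 min⁻¹)
    intermediate C → side product B (k = 0.00528 min⁻¹)
    intermediate A ⇌ intermediate B (K = 0.370, k = 0.169 min⁻¹)

Intermediate A feeds side product A, and intermediate B returns to intermediate A. In the run without that return, the ratio at 12 h rises from 1.91 to 8.02, and the ratio at 20 min rises from 0.150 to 0.443.

In the neighbour flask with 0.045 M of starting material, a quarter of the flask's charge, the end split again gives 1.84. The computed ratio there at 12 h is 1.91, from 46.4% of target and 24.3% of side product A.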